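**Plan**
- Retrosynthesis: the dienyl side chain is cut at C11–C12 (Negishi coupling), the C18 ester and the 6‑acetate are traced back to an acetal and a ketone, and ring A and ring B are then opened together at C5–C10 and C8–C9 by an intramolecular Diels–Alder disconnection.
- Enabling feature: in ring B the segment C5–C6(O)–C7–C8(=C17) is a masked 2‑silyloxy vinylallene and C9=C10 with C11 is an (E)‑enal; the C1–C3 chain of ring A is the tether, so one cycloaddition gives both rings, the C6 oxygen and the exocyclic C8=C17 alkene.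
- Forward: the acyclic chain is built linearly (C4 quaternary centre by Johnson–Claisen rearrangement, C18 by ozonolysis and acetalisation, dienophile by Negishi coupling, diene from a Weinreb amide); the cycloaddition closes ring A and ring B at once; C6 reduction, C18 oxidation and side‑chain coupling finish.
- Stereochemistry: a CBS reduction sets a carbinol whose chirality is transferred to C4; C4 (bulky acetal anti to the forming bond), the E‑enal and the endo, trans‑fused transition state set C5, C9 and C10; C6 comes from a thermodynamic ketone reduction; alkene geometries come from syn carbo‑ and hydrometalation.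

Key step: step 10

Remark: labdane atom numbers are used for the bicyclic compounds (C17 = exocyclic methylene carbon on C8, C18 = the C4 carbon that ends as the ester, C19 = C4 methyl, C20 = C10 methyl); but‑1‑en‑3‑yne is assumed to be purchasable as a solution.

**Step 1**
Reactants: 1 5-chloropent-1-yne
Product: 3 (E)-7-chloro-4-methylhept-3-en-2-one, via alkenylalane 2 (not isolated)
Conditions: Me3Al, Cp2ZrCl2 (cat.), CH2Cl2, 0 °C to rt; then AcCl, −20 to 0 °C
Reagents that add atoms: trimethylaluminium (C[Al](C)C); acetyl chloride (CC(Cl)=O)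
Why: Negishi carboalumination adds methyl and aluminium syn across the alkyne with methyl on the internal carbon, and acylation of the alkenyl–aluminium bond with retention should give the E‑enone.

**Step 2**
Reactants: 3 (E)-7-chloro-4-methylhept-3-en-2-one
Product: 4 (2S,3E)-7-chloro-4-methylhept-3-en-2-ol
Conditions: (R)-Me-CBS oxazaborolidine (0.1 equiv), BH3·SMe2, THF, −20 °C; MeOH quench
Reagents that add atoms: none
Why: Corey–Bakshi–Shibata reduction, in which the alkenyl group acts as the large substituent, so the (R)-catalyst should give the (S)-carbinol.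

**Step 3**
Reactants: 4 (2S,3E)-7-chloro-4-methylhept-3-en-2-ol
Product: 6 methyl (3S,4E)-3-(3-chloropropyl)-3-methylhex-4-enoate, via ketene acetal 5 (not isolated)
Conditions: MeC(OMe)3, EtCO2H (cat.), xylene, 135 °C, MeOH distilled off
Reagents that add atoms: trimethyl orthoacetate (CC(OC)(OC)OC)
Why: Johnson–Claisen rearrangement through a chair transition state with the carbinol methyl equatorial (enforced by 1,3-allylic strain against the cis methyl on the alkene) should transfer the C–O chirality suprafacially to the new quaternary carbon (future C4, S) and give the E-propenyl group.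

**Step 4**
Reactants: 6 methyl (3S,4E)-3-(3-chloropropyl)-3-methylhex-4-enoate
Product: 8 methyl (3S)-6-chloro-3-(dimethoxymethyl)-3-methylhexanoate, via aldehyde 7 (not isolated)
Conditions: O3, CH2Cl2–MeOH, −78 °C; Me2S; then HC(OMe)3, TsOH (cat.), MeOH, rt
Reagents that add atoms: trimethyl orthoformate (COC(OC)OC); methanol (CO)
Why: ozonolysis of the only alkene turns the propenyl group into the C18 aldehyde, and acid-catalysed acetalisation masks it as the branched dimethyl acetal that later steers the cycloaddition.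

**Step 5**
Reactants: 9 but-2-yn-1-ol
Product: 11 (E)-3-iodobut-2-en-1-ol, via alkenylzirconocene 10 (not isolated)
Conditions: Cp2Zr(H)Cl (2.2 equiv), THF, rt; then I2, 0 °C
Reagents that add atoms: iodine (II)
Why: hydrozirconation adds H and Zr syn with zirconium on the carbon remote from the oxygen-bearing CH2, and iodinolysis with retention should give the E-iodide.

**Step 6**
Reactants: 8 methyl (3S)-6-chloro-3-(dimethoxymethyl)-3-methylhexanoate; 11 (E)-3-iodobut-2-en-1-ol
Product: 14 methyl (3S,7E)-3-(dimethoxymethyl)-9-hydroxy-3,7-dimethylnon-7-enoate, via alkyl iodide 12 (not isolated), via alkylzinc iodide 13 (not isolated)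
Conditions: NaI, DMA, 80 °C; Zn dust (TMSCl-activated), 50 °C; then 11, Pd(OAc)2 (3 mol%), SPhos (6 mol%), THF–DMA, rt
Reagents that add atoms: none
Why: Finkelstein exchange and zinc insertion give a primary alkylzinc that tolerates ester and acetal, and Negishi sp3–sp2 coupling should proceed with retention of the E geometry faster than protonation by the free hydroxyl.

**Step 7**
Reactants: 14 methyl (3S,7E)-3-(dimethoxymethyl)-9-hydroxy-3,7-dimethylnon-7-enoate
Product: 15 (3S,7E)-3-(dimethoxymethyl)-9-hydroxy-N-methoxy-N,3,7-trimethylnon-7-enamide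
Conditions: MeNHOMe·HCl, iPrMgCl, THF, −20 to 0 °C
Reagents that add atoms: N,O-dimethylhydroxylamine hydrochloride (CNOC.Cl)
Why: Weinreb amide formation by aminolysis of the methyl ester with the magnesium amide, the hydroxyl being carried as its magnesium alkoxide.

**Step 8**
Reactants: 15 (3S,7E)-3-(dimethoxymethyl)-9-hydroxy-N-methoxy-N,3,7-trimethylnon-7-enamide
Product: 17 (6S,10E)-6-(dimethoxymethyl)-12-hydroxy-6,10-dimethyldodeca-1,2,10-trien-4-one, via propargyl ketone 16 (not isolated)
Conditions: propargylmagnesium bromide (3 equiv), Et2O–THF, −78 °C; aq. NH4Cl; then Et3N (0.2 equiv), CH2Cl2, rt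
Reagents that add atoms: propargylmagnesium bromide (C#CC[Mg]Br)
Why: Weinreb ketone synthesis (the chelated tetrahedral intermediate prevents over-addition) gives the β,γ-alkynyl ketone, which the amine should isomerise by prototropic shift to the conjugated allenyl ketone.

**Step 9**
Reactants: 17 (6S,10E)-6-(dimethoxymethyl)-12-hydroxy-6,10-dimethyldodeca-1,2,10-trien-4-one
Product: 18 (2E,7S)-7-(dimethoxymethyl)-3,7-dimethyl-9-oxododeca-2,10,11-trienal
Conditions: MnO2 (20 equiv), CH2Cl2, rt
Reagents that add atoms: none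
Why: chemoselective allylic oxidation with activated MnO2 should give the E-enal without touching the allenyl ketone or the acetal.

**Step 10**
Reactants: 18 (2E,7S)-7-(dimethoxymethyl)-3,7-dimethyl-9-oxododeca-2,10,11-trienal
Product: 20 (4S,5S,9R,10R)-6-[(tert-butyldimethylsilyl)oxy]-18,18-dimethoxy-12,13,14,15,16-pentanorlabda-6,8(17)-dien-11-al, via silyloxy vinylallene 19 (not isolated)
Conditions: TBSOTf (1.1 equiv), iPr2NEt (2.5 equiv), CH2Cl2, −78 °C; then PhMe, BHT (cat.), 25 to 60 °C
Reagents that add atoms: tert-butyldimethylsilyl triflate (CC(C)(C)[Si](C)(C)OS(=O)(=O)C(F)(F)F)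
Why: Soft enolisation at C5, the only enolisable position of the allenyl ketone, should give the (Z)-2-silyloxy vinylallene 19, whose C5=C6–C7=C8 diene then adds to the tethered C9=C10 enal in a concerted but asynchronous normal-demand [4+2] cycloaddition (nucleophilic C5 to the enal β-carbon C10, C9 to the central allene carbon C8). The closest known reaction types are the intramolecular Diels–Alder reactions of vinylallenes and of 2-silyloxy dienes with enals (type 1, four-atom tether). Ring B is the cyclohexene made by the cycloaddition itself and contains both new bonds, and ring A is closed as the fused six-membered ring through the C5–C10 bond with the C1–C3 tether in a chair; the distal allene π bond stays as the exocyclic C8=C17 alkene and the enol ether keeps the oxygen on C6. Suprafacial addition to the E-enal sets C9 and C10 with C11 cis to C20, and the endo-aldehyde, exo-tether transition state sets C5 with H-5 anti to C20 (trans-decalin). Relative to the preset C4 centre, one C4 substituent must lie nearly eclipsed with the (Z)-C6–OSi bond and syn to the incoming C20 methyl and only the methyl group fits there, so the branched dimethoxymethyl group should stand anti to the forming C5–C10 bond and end equatorial with C19 axial and cis to C20. The step needs periselectivity (inner allene π bond as diene terminus, C=C and not C=O as the 2π partner), which the tether length secures, and chemoselective enolisation of the ketone beside the enal and the acetal, which the low temperature and the hindered amine should secure.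

**Step 11**
Reactants: 20 (4S,5S,9R,10R)-6-[(tert-butyldimethylsilyl)oxy]-18,18-dimethoxy-12,13,14,15,16-pentanorlabda-6,8(17)-dien-11-al
Product: 21 (4S,5S,9R,10S)-6-[(tert-butyldimethylsilyl)oxy]-18,18-dimethoxy-12,13,14,15,16-pentanorlabda-6,8(17)-dien-11-ol
Conditions: NaBH4, MeOH–CH2Cl2, −20 °C
Reagents that add atoms: none
Why: borohydride reduction of the aldehyde secures the epimerisable C9 centre while the silyl dienol ether and the acetal should survive.

**Step 12**
Reactants: 21 (4S,5S,9R,10S)-6-[(tert-butyldimethylsilyl)oxy]-18,18-dimethoxy-12,13,14,15,16-pentanorlabda-6,8(17)-dien-11-ol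
Product: 23 (4S,5S,6R,9R,10S)-18,18-dimethoxy-12,13,14,15,16-pentanorlabd-8(17)-ene-6,11-diol, via ketone 22 (not isolated)
Conditions: Bu4NF–AcOH (1:1), THF, −78 to −20 °C; pH 7 buffer; then SmI2, H2O, Et3N, THF, rt
Reagents that add atoms: none
Why: kinetic protodesilylation of the silyl dienol ether at the α-carbon C7 should give the deconjugated 8(17)-en-6-one, and electron-transfer reduction with SmI2 should place the new hydroxyl equatorial (6R), away from the syn-axial C19 and C20 methyl groups.

**Step 13**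
Reactants: 23 (4S,5S,6R,9R,10S)-18,18-dimethoxy-12,13,14,15,16-pentanorlabd-8(17)-ene-6,11-diol
Product: 24 (4S,5S,6R,9R,10R)-11-iodo-18,18-dimethoxy-12,13,14,15,16-pentanorlabd-8(17)-en-6-ol
Conditions: I2, PPh3, imidazole, CH2Cl2, 0 °C
Reagents that add atoms: iodine (II)
Why: Appel-type iodination should be selective for the primary alcohol over the hindered secondary hydroxyl next to C4.

**Step 14**
Reactants: 24 (4S,5S,6R,9R,10R)-11-iodo-18,18-dimethoxy-12,13,14,15,16-pentanorlabd-8(17)-en-6-ol
Product: 25 (4S,5S,6R,9R,10R)-11-iodo-18,18-dimethoxy-12,13,14,15,16-pentanorlabd-8(17)-en-6-yl acetate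
Conditions: Ac2O, DMAP (cat.), pyridine, 40 °C
Reagents that add atoms: acetic anhydride (CC(=O)OC(C)=O)
Why: DMAP-catalysed acylation installs the 6-acetate with retention at C6.

**Step 15**
Reactants: 25 (4S,5S,6R,9R,10R)-11-iodo-18,18-dimethoxy-12,13,14,15,16-pentanorlabd-8(17)-en-6-yl acetate
Product: 26 (4S,5S,6R,9R,10R)-6-acetoxy-11-iodo-12,13,14,15,16-pentanorlabd-8(17)-en-18-al
Conditions: TsOH·H2O (0.2 equiv), acetone–H2O (10:1), 40 °C
Reagents that add atoms: water (O)
Why: mild acid-catalysed acetal hydrolysis should free the C18 aldehyde and spare the exocyclic alkene, the acetate and the primary iodide.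

**Step 16**
Reactants: 26 (4S,5S,6R,9R,10R)-6-acetoxy-11-iodo-12,13,14,15,16-pentanorlabd-8(17)-en-18-al
Product: 28 methyl (4S,5S,6R,9R,10R)-6-acetoxy-11-iodo-12,13,14,15,16-pentanorlabd-8(17)-en-18-oate, via carboxylic acid 27 (not isolated)
Conditions: NaClO2, NaH2PO4, 2-methylbut-2-ene, tBuOH–H2O, rt; then TMSCHN2, PhMe–MeOH, 0 °C
Reagents that add atoms: sodium chlorite ([Na+].[O-]Cl=O); (trimethylsilyl)diazomethane (C[Si](C)(C)C=[N+]=[N-])
Why: Pinnick oxidation converts the hindered aldehyde to the acid with hypochlorous acid scavenged by the excess alkene, and methylation with the diazoalkane gives the ester without base.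

**Step 17**
Reactants: 29 but-1-en-3-yne
Product: 31 (E)-1-iodo-2-methylbuta-1,3-diene, via dienylalane 30 (not isolated)
Conditions: Me3Al, Cp2ZrCl2 (cat.), CH2Cl2, 0 °C to rt; then I2, THF, −30 °C
Reagents that add atoms: trimethylaluminium (C[Al](C)C); iodine (II)
Why: Negishi carboalumination of the alkyne (syn, methyl on the internal carbon, alkene untouched) and iodinolysis with retention should give the E-dienyl iodide.

**Step 18**
Reactants: 28 methyl (4S,5S,6R,9R,10R)-6-acetoxy-11-iodo-12,13,14,15,16-pentanorlabd-8(17)-en-18-oate; 31 (E)-1-iodo-2-methylbuta-1,3-diene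
Product: 33 methyl (4S,5S,6R,9R,10S,12E)-6-acetoxylabda-8(17),12,14-trien-18-oate, via alkylzinc iodide 32 (not isolated)
Conditions: Zn dust (I2-activated), DMA, 50 °C; then 31, Pd(OAc)2 (3 mol%), SPhos (6 mol%), THF, rt
Reagents that add atoms: none
Why: zinc insertion into the primary iodide tolerates ester and acetate, and Negishi coupling with the dienyl iodide should form C11–C12 with retention of the 12E geometry.

**Compound list**
1 | 5-chloropent-1-yne | C#CCCCCl | starting material
2 | (E)-(5-chloro-2-methylpent-1-en-1-yl)dimethylalane | C[Al](C)/C=C(\C)CCCCl | intermediate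
3 | (E)-7-chloro-4-methylhept-3-en-2-one | CC(=O)/C=C(\C)CCCCl | intermediate
4 | (2S,3E)-7-chloro-4-methylhept-3-en-2-ol | C[C@H](O)/C=C(\C)CCCCl | intermediate
5 | (2S,3E)-7-chloro-2-[(1-methoxyethenyl)oxy]-4-methylhept-3-ene (ketene acetal) | C=C(OC)O[C@@H](C)/C=C(\C)CCCCl | intermediate
6 | methyl (3S,4E)-3-(3-chloropropyl)-3-methylhex-4-enoate | ClCCC[C@](CC(=O)OC)(C)/C=C/C | intermediate
7 | methyl (3S)-6-chloro-3-formyl-3-methylhexanoate | ClCCC[C@](CC(=O)OC)(C)C=O | intermediate
8 | methyl (3S)-6-chloro-3-(dimethoxymethyl)-3-methylhexanoate | ClCCC[C@](CC(=O)OC)(C)C(OC)OC | intermediate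
9 | but-2-yn-1-ol | CC#CCO | starting material
10 | (E)-(4-hydroxybut-2-en-2-yl)zirconocene chloride (O–H zirconated in the flask) | C/C(=C\CO)[Zr](Cl)(C1C=CC=C1)C1C=CC=C1 | intermediate
11 | (E)-3-iodobut-2-en-1-ol | OC/C=C(\C)I | intermediate
12 | methyl (3S)-3-(dimethoxymethyl)-6-iodo-3-methylhexanoate | ICCC[C@](CC(=O)OC)(C)C(OC)OC | intermediate
13 | [(4S)-4-(dimethoxymethyl)-6-methoxy-4-methyl-6-oxohexyl]zinc iodide | I[Zn]CCC[C@](CC(=O)OC)(C)C(OC)OC | intermediate
14 | methyl (3S,7E)-3-(dimethoxymethyl)-9-hydroxy-3,7-dimethylnon-7-enoate | OC/C=C(\C)CCC[C@](CC(=O)OC)(C)C(OC)OC | intermediate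
15 | (3S,7E)-3-(dimethoxymethyl)-9-hydroxy-N-methoxy-N,3,7-trimethylnon-7-enamide | OC/C=C(\C)CCC[C@](CC(=O)N(C)OC)(C)C(OC)OC | intermediate
16 | (6S,10E)-6-(dimethoxymethyl)-12-hydroxy-6,10-dimethyldodec-10-en-1-yn-4-one | OC/C=C(\C)CCC[C@](CC(=O)CC#C)(C)C(OC)OC | intermediate
17 | (6S,10E)-6-(dimethoxymethyl)-12-hydroxy-6,10-dimethyldodeca-1,2,10-trien-4-one | OC/C=C(\C)CCC[C@](CC(=O)C=C=C)(C)C(OC)OC | intermediate
18 | (2E,7S)-7-(dimethoxymethyl)-3,7-dimethyl-9-oxododeca-2,10,11-trienal | O=C/C=C(\C)CCC[C@](CC(=O)C=C=C)(C)C(OC)OC | intermediate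
19 | (2E,7S,8Z)-9-[(tert-butyldimethylsilyl)oxy]-7-(dimethoxymethyl)-3,7-dimethyldodeca-2,8,10,11-tetraenal | O=C/C=C(\C)CCC[C@](/C=C(\O[Si](C)(C)C(C)(C)C)C=C=C)(C)C(OC)OC | intermediate
20 | (4S,5S,9R,10R)-6-[(tert-butyldimethylsilyl)oxy]-18,18-dimethoxy-12,13,14,15,16-pentanorlabda-6,8(17)-dien-11-al | O=C[C@@H]1C(=C)C=C(O[Si](C)(C)C(C)(C)C)[C@H]2[C@@]1(C)CCC[C@]2(C)C(OC)OC | intermediate
21 | (4S,5S,9R,10S)-6-[(tert-butyldimethylsilyl)oxy]-18,18-dimethoxy-12,13,14,15,16-pentanorlabda-6,8(17)-dien-11-ol | OC[C@@H]1C(=C)C=C(O[Si](C)(C)C(C)(C)C)[C@H]2[C@@]1(C)CCC[C@]2(C)C(OC)OC | intermediate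
22 | (4S,5S,9R,10S)-11-hydroxy-18,18-dimethoxy-12,13,14,15,16-pentanorlabd-8(17)-en-6-one | OC[C@@H]1C(=C)CC(=O)[C@H]2[C@@]1(C)CCC[C@]2(C)C(OC)OC | intermediate
23 | (4S,5S,6R,9R,10S)-18,18-dimethoxy-12,13,14,15,16-pentanorlabd-8(17)-ene-6,11-diol | OC[C@@H]1C(=C)C[C@@H](O)[C@H]2[C@@]1(C)CCC[C@]2(C)C(OC)OC | intermediate
24 | (4S,5S,6R,9R,10R)-11-iodo-18,18-dimethoxy-12,13,14,15,16-pentanorlabd-8(17)-en-6-ol | IC[C@@H]1C(=C)C[C@@H](O)[C@H]2[C@@]1(C)CCC[C@]2(C)C(OC)OC | intermediate
25 | (4S,5S,6R,9R,10R)-11-iodo-18,18-dimethoxy-12,13,14,15,16-pentanorlabd-8(17)-en-6-yl acetate | IC[C@@H]1C(=C)C[C@@H](OC(C)=O)[C@H]2[C@@]1(C)CCC[C@]2(C)C(OC)OC | intermediate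
26 | (4S,5S,6R,9R,10R)-6-acetoxy-11-iodo-12,13,14,15,16-pentanorlabd-8(17)-en-18-al | IC[C@@H]1C(=C)C[C@@H](OC(C)=O)[C@H]2[C@@]1(C)CCC[C@]2(C)C=O | intermediate
27 | (4S,5S,6R,9R,10R)-6-acetoxy-11-iodo-12,13,14,15,16-pentanorlabd-8(17)-en-18-oic acid | IC[C@@H]1C(=C)C[C@@H](OC(C)=O)[C@H]2[C@@]1(C)CCC[C@]2(C)C(=O)O | intermediate
28 | methyl (4S,5S,6R,9R,10R)-6-acetoxy-11-iodo-12,13,14,15,16-pentanorlabd-8(17)-en-18-oate | IC[C@@H]1C(=C)C[C@@H](OC(C)=O)[C@H]2[C@@]1(C)CCC[C@]2(C)C(=O)OC | intermediate
29 | but-1-en-3-yne | C=CC#C | starting material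
30 | (E)-dimethyl(2-methylbuta-1,3-dien-1-yl)alane | C[Al](C)/C=C(\C)C=C | intermediate
31 | (E)-1-iodo-2-methylbuta-1,3-diene | I/C=C(\C)C=C | intermediate
32 | alkylzinc iodide from 28 (C11–ZnI, otherwise as 28) | I[Zn]C[C@@H]1C(=C)C[C@@H](OC(C)=O)[C@H]2[C@@]1(C)CCC[C@]2(C)C(=O)OC | intermediate
33 | methyl (4S,5S,6R,9R,10S,12E)-6-acetoxylabda-8(17),12,14-trien-18-oate | C=C/C(C)=C/C[C@@H]1C(=C)C[C@@H](OC(C)=O)[C@H]2[C@@]1(C)CCC[C@]2(C)C(=O)OC | target

**Step count**
Total: 18 steps. Longest linear sequence: 16 steps (steps 1–4, 6–16 and 18).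

**Steps most likely to fail**

1. Step 10. During soft enolisation the amine may add to the allenyl ketone and start oligomerisation, the enal may be silylated at its γ-position, the acetal may ionise, and endo or facial control may be incomplete. The fallback uses a plain 2-silyloxy diene and makes the exocyclic alkene afterwards; it sets out from 15 and comes back at 22. Addition of (E)-prop-1-enylmagnesium bromide to 15 gives the propenyl ketone (2E,6S,10E)-6-(dimethoxymethyl)-12-hydroxy-6,10-dimethyldodeca-2,10-dien-4-one F1. MnO2 gives the enal (2E,7S,10E)-7-(dimethoxymethyl)-3,7-dimethyl-9-oxododeca-2,10-dienal F2. TBSOTf and iPr2NEt give the silyloxy triene F3, which on warming should undergo the same acetal-controlled intramolecular Diels–Alder reaction to the 8-methyl cycloadduct F4 (C17 cis to C11). NaBH4 gives the alcohol F5, and Saegusa–Ito oxidation (Pd(OAc)2, MeCN) gives the 7-en-6-one F6. Deprotonation with LiN(iPr)2 (2.2 equiv, THF–DMPU, −78 °C) at the C17 methyl and kinetic α-protonation with AcOH at −78 °C should give 22, which goes on as in step 12.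

2. Step 12. The 8(17) alkene may migrate into conjugation with the ketone before the reduction, or the electron-transfer reduction may show too little preference for the equatorial alcohol. The fallback replaces the thermodynamic reduction by kinetic reduction and inversion; it sets out from 22 and comes back at 25. NaBH4–CeCl3 at −78 °C, added directly after the desilylation, should attack the face away from C19 and C20 and give the axial 6-epi diol F7. Appel iodination gives the 6-epi iodo alcohol F8, and a Mitsunobu reaction with acetic acid (PPh3, diisopropyl azodicarboxylate) inverts C6 and gives 25.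

3. Step 8. The ynone may isomerise past the allene to the conjugated alkynyl ketone, the allenyl ketone may polymerise under base, or a second equivalent of the reagent may add. The fallback builds the ketone by aldehyde propargylation and oxidation; it sets out from 15 and comes back at 18. iBu2AlH reduces 15 to the aldehyde (3S,7E)-3-(dimethoxymethyl)-9-hydroxy-3,7-dimethylnon-7-enal F9. Barbier propargylation (propargyl bromide, Zn, THF–aq. NH4Cl) gives the homopropargylic diol F10. Dess–Martin periodinane oxidises both hydroxyl groups to the ynone enal F11, and Et3N isomerises it to 18, so that step 9 is not needed.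

**Further compounds**
F1 | step 10 | (2E,6S,10E)-6-(dimethoxymethyl)-12-hydroxy-6,10-dimethyldodeca-2,10-dien-4-one | OC/C=C(\C)CCC[C@](CC(=O)/C=C/C)(C)C(OC)OC
F2 | step 10 | (2E,7S,10E)-7-(dimethoxymethyl)-3,7-dimethyl-9-oxododeca-2,10-dienal | O=C/C=C(\C)CCC[C@](CC(=O)/C=C/C)(C)C(OC)OC
F3 | step 10 | (2E,7S,8Z,10E)-9-[(tert-butyldimethylsilyl)oxy]-7-(dimethoxymethyl)-3,7-dimethyldodeca-2,8,10-trienal | O=C/C=C(\C)CCC[C@](/C=C(\O[Si](C)(C)C(C)(C)C)/C=C/C)(C)C(OC)OC
F4 | step 10 | (4S,5S,8R,9R,10R)-6-[(tert-butyldimethylsilyl)oxy]-18,18-dimethoxy-12,13,14,15,16-pentanorlabd-6-en-11-al | O=C[C@@H]1[C@H](C)C=C(O[Si](C)(C)C(C)(C)C)[C@H]2[C@@]1(C)CCC[C@]2(C)C(OC)OC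
F5 | step 10 | (4S,5S,8S,9R,10S)-6-[(tert-butyldimethylsilyl)oxy]-18,18-dimethoxy-12,13,14,15,16-pentanorlabd-6-en-11-ol | OC[C@@H]1[C@H](C)C=C(O[Si](C)(C)C(C)(C)C)[C@H]2[C@@]1(C)CCC[C@]2(C)C(OC)OC
F6 | step 10 | (4S,5S,9R,10S)-11-hydroxy-18,18-dimethoxy-12,13,14,15,16-pentanorlabd-7-en-6-one | OC[C@@H]1C(C)=CC(=O)[C@H]2[C@@]1(C)CCC[C@]2(C)C(OC)OC
F7 | step 12 | (4S,5S,6S,9R,10S)-18,18-dimethoxy-12,13,14,15,16-pentanorlabd-8(17)-ene-6,11-diol | OC[C@@H]1C(=C)C[C@H](O)[C@H]2[C@@]1(C)CCC[C@]2(C)C(OC)OC
F8 | step 12 | (4S,5S,6S,9R,10R)-11-iodo-18,18-dimethoxy-12,13,14,15,16-pentanorlabd-8(17)-en-6-ol | IC[C@@H]1C(=C)C[C@H](O)[C@H]2[C@@]1(C)CCC[C@]2(C)C(OC)OC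
F9 | step 8 | (3S,7E)-3-(dimethoxymethyl)-9-hydroxy-3,7-dimethylnon-7-enal | OC/C=C(\C)CCC[C@](CC=O)(C)C(OC)OC
F10 | step 8 | (6S,10E)-6-(dimethoxymethyl)-6,10-dimethyldodec-10-en-1-yne-4,12-diol (both C4 epimers) | OC/C=C(\C)CCC[C@](CC(O)CC#C)(C)C(OC)OC
F11 | step 8 | (2E,7S)-7-(dimethoxymethyl)-3,7-dimethyl-9-oxododec-2-en-11-ynal | O=C/C=C(\C)CCC[C@](CC(=O)CC#C)(C)C(OC)OC
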